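The earlier runs and the new flask are calculated from invented constants.

Thursday's flask asks how far a racemate gets on a single-handed catalyst by 8.0 min, and how one-sided its product is by then.

in all of them: precatalyst 76 µM
- Thursday's: left-handed substrate 21 mM; right-handed substrate 21 mM; partner 63 mM; the very flask that is asked about, followed so far
- Monday's: left-handed substrate 10 mM; right-handed substrate 10 mM; partner 63 mM; run made earlier
- flask: left-handed substrate 21 mM; right-handed substrate 21 mM; partner 63.0 mM; time 8.0 min

- excess of left-handed product over right-handed product in the product at 10 s
- excess of left-handed product over right-handed product in the product at 8.0 min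
- part of the left-handed substrate and right-handed substrate charged together that has reacted at 8.0 min

- catalyst is single-handed; left-handed substrate and right-handed substrate are mirror images of each other, charged as a racemate, each of them at the stated concentration
- the numbers in the tables scatter by 1.5 percentage points (one standard deviation)
- candidate steps: partner + catalyst + left-handed substrate -> catalyst + left-handed product; partner + catalyst + right-handed substrate -> catalyst + right-handed product; left-handed substrate <-> right-handed substrate; partner + precatalyst -> catalyst + spent reagent; 2 partner -> homo dimer; partner -> decomposed reagent
- an excess is the difference of the two amounts in percent of their sum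
- an excess is below zero if the other one leads

Thursday's run (percent of the left-handed substrate and right-handed substrate together charged)

| time / s | left-handed product / % | right-handed product / % |
|---|---|---|
| 10.0 | 0 | 4 |
| 15.0 | 0 | 0 |
| 25.0 | 4 | 1 |
| 40.0 | 1 | 1 |
| 60.0 | 5 | 0 |

Monday's run (percent of the left-handed substrate and right-handed substrate together charged)

| time / min | left-handed product / % | right-handed product / % |
|---|---|---|
| 1.50 | 5 | 0 |
| 3.00 | 11 | 0 |
| 5.00 | 17 | 2 |
| 6.00 | 19 | 3 |
| 8.00 | 19 | 1 |

(readings scatter by 1.5 percentage points)

Thursday's table says little by itself: at 10.0 s it reads 0 % left-handed and 4 % right-handed product, so a scatter of 1.5 percentage points swamps any early excess. Its last left-handed reading, 5 % at 60.0 s, still matters: it equals Monday's 5 % at 1.50 min, although Thursday's charge is twice Monday's. Within that scatter, percent conversion shows no fall with the substrate charge.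

Monday's left-handed column climbs and then flattens, reading 19 % at 6.00 min and 19 % at 8.00 min. Taking the mean of these, 19.0 %, counting each hand as half the charge and none crossing over, 62.0 % of Monday's left-handed substrate remains. The right-handed readings at those times average 2.00 %. Monday's product has taken 4.20 mM of 63 mM of partner, so the flattening comes from something other than this consumption.

The quantity to carry is the reach: the natural logarithm of charged over remaining left-handed substrate on the plateau, read from Monday's run as 0.478. For a step first order in substrate, with the same partner and precatalyst charges and a stop that takes no substrate, the reach does not depend on the substrate charge. My reckoning therefore puts Thursday's flask at Monday's plateau, 21.0 % reacted. Monday's means give an excess of 81.0 %, but one standard deviation of the right-handed mean widens this to between 72.3 % and 90.6 %.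

The forecast gives an excess of 87 % at 10 s and 83 % at 8.0 min, with 21 % reacted, takes a selectivity factor near 14, and holds that “the stop must come from partner or catalyst dying independently of substrate”.

The simulation gives an excess of 91.8 % at 10 s and 90.1 % at 8.0 min, with 21.1 % reacted. The final excess stands 7.1 points above the forecast, inside my band.

    partner + catalyst + left-handed substrate → catalyst + left-handed product (k = 1020 M⁻² s⁻¹)
    partner + catalyst + right-handed substrate → catalyst + right-handed product (k = 43.4 M⁻² s⁻¹)
    left-handed substrate ⇌ right-handed substrate (k = 5.96 × 10⁻⁴ s⁻¹)
    partner + precatalyst → catalyst + spent reagent (k = 0.285 M⁻¹ s⁻¹)
    2 partner → homo dimer (k = 0.0267 M⁻¹ s⁻¹)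
    partner → decomposed reagent (k = 0.00337 s⁻¹)

The neighbouring flask charges 160 mM of partner instead of 63.0 mM. Scaling Monday's reach with the partner charge gives 1.21, a reckoned 29.8 % of the left-handed substrate remaining. At 8.0 min the neighbour reaches 0.942, against 0.420 for Thursday's flask, and holds 36.0 mM of homo dimer against 8.31 mM. It keeps 39 % of its left-handed substrate, with 38.6 % of both hands reacted.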